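The whole route rests on cutting the C2–C3 bond of the flavanone ring C. C2 carries the ring B aryl group and the ring oxygen O1 at once, so this cut turns ring C into an ordinary benzyl ether of a ring A phenol, with C2 as its OCH2 carbon and C3 as the terminal carbon of an acyl side chain. In the forward sense a chiral rhodium carbene at C3 inserts into one enantiotopic C–H bond of that OCH2 group, which forms C2–C3, closes ring C and fixes the (2S) centre in a single operation. The precursor is a 2-(diazoacetyl)aryl benzyl ether that already holds the benzyl-protected kaempferol 3-O-aryl ether, with a silyl ether as second ortho group.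

Key step: step 12

Assumption: the enantiomer of the prolinate catalyst is chosen so that it delivers the (2S) product; the sense of induction is to be confirmed on the first run by the CD curve of the key-step product, and both antipodes of Rh2(DOSP)4 are commercial.

Design notes:
- The second ortho oxygen of ring A is a triisopropylsilyl ether. It offers no C–H bond within reach of the carbene. It is removed by buffered fluoride, so no Lewis acid meets the product, whose C2–O1 bond is an ionisable para-aryloxybenzyl ether.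
- The diazoketone is made from a methyl ketone by diazo transfer. This avoids diazomethane, an acid chloride, and the hydrolysis of a hindered benzoate in the presence of the flavone.
- Abbreviation: "Kf" is the 5,7-bis(benzyloxy)-2-[4-(benzyloxy)phenyl]-4-oxo-4H-chromen-3-yl group (tri-O-benzylkaempferol-3-yl). Full SMILES are in the compound list.

Step 1
Reactants: 1 2',4',6'-trihydroxyacetophenone
Product: 2 1-[2,4-bis(benzyloxy)-6-hydroxyphenyl]ethan-1-one
Conditions: BnBr (2.1 equiv), K2CO3 (2.2 equiv), DMF, rt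
Reagents that add atoms: benzyl bromide, BrCc1ccccc1
Why: Williamson etherification in which the para and one ortho phenoxide are benzylated while the last ortho OH, held in a hydrogen bond to the ketone, stays free.

Step 2
Reactants: 2 1-[2,4-bis(benzyloxy)-6-hydroxyphenyl]ethan-1-one; 3 4-(benzyloxy)benzaldehyde
Product: 4 (E)-1-[2,4-bis(benzyloxy)-6-hydroxyphenyl]-3-[4-(benzyloxy)phenyl]prop-2-en-1-one
Conditions: KOH (50% aq.), EtOH/THF, rt
Reagents that add atoms: none
Why: Claisen–Schmidt condensation in which the methyl ketone enolate adds to the non-enolisable aldehyde and the aldol loses water to the conjugated (E)-chalcone.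

Step 3
Reactants: 4 (E)-1-[2,4-bis(benzyloxy)-6-hydroxyphenyl]-3-[4-(benzyloxy)phenyl]prop-2-en-1-one
Product: 5 5,7-bis(benzyloxy)-2-[4-(benzyloxy)phenyl]-4H-chromen-4-one
Conditions: I2 (10 mol%), DMSO, 130 °C
Reagents that add atoms: none
Why: Iodine-catalysed oxidative cyclisation of a 2'-hydroxychalcone, in which oxa-Michael closure, alpha-iodination and loss of HI give the flavone while DMSO regenerates iodine.

Step 4
Reactants: 5 5,7-bis(benzyloxy)-2-[4-(benzyloxy)phenyl]-4H-chromen-4-one
Product: 7 5,7-bis(benzyloxy)-2-[4-(benzyloxy)phenyl]-3-hydroxy-4H-chromen-4-one, via flavone 2,3-epoxide 6 (not isolated)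
Conditions: DMDO (about 0.07 M in acetone, 2 equiv), CH2Cl2, 0 °C; then p-TsOH·H2O (cat.), CH2Cl2, rt
Reagents that add atoms: dimethyldioxirane, CC1(C)OO1
Why: Dioxirane epoxidation of the enol-ether-like C2=C3 bond followed by acid-catalysed epoxide opening and tautomerisation, the established flavone-to-flavonol oxidation for 5,7-dioxygenated systems, where the Algar–Flynn–Oyamada reaction of the chalcone would give aurones.

Step 5
Reactants: 7 5,7-bis(benzyloxy)-2-[4-(benzyloxy)phenyl]-3-hydroxy-4H-chromen-4-one; 8 4-fluorobenzaldehyde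
Product: 9 4-(Kf-oxy)benzaldehyde
Conditions: Cs2CO3, DMSO (degassed), 90 °C, Ar
Reagents that add atoms: none
Why: Nucleophilic aromatic substitution (SNAr) in which the flavonolate of the only free hydroxyl displaces fluoride para to the formyl group through a Meisenheimer intermediate, air being excluded because flavonolates are cleaved by oxygen.

Step 6
Reactants: 9 4-(Kf-oxy)benzaldehyde
Product: 10 [4-(Kf-oxy)phenyl]methanol
Conditions: NaBH4, THF/MeOH, 0 °C
Reagents that add atoms: none
Why: Borohydride reduction that should touch only the formyl group, because the vinylogous-ester carbonyl of the 5-alkoxyflavone is far less electrophilic at 0 °C.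

Step 7
Reactants: 10 [4-(Kf-oxy)phenyl]methanol
Product: 11 4-(Kf-oxy)benzyl bromide
Conditions: CBr4, PPh3, CH2Cl2, 0 °C
Reagents that add atoms: carbon tetrabromide, BrC(Br)(Br)Br
Why: Appel bromination converts the primary benzylic alcohol into the bromide under neutral conditions, so no acid is present that could cleave the chelated 5-O-benzyl ether.

Step 8
Reactants: 1 2',4',6'-trihydroxyacetophenone
Product: 12 1-[4-(benzyloxy)-2,6-dihydroxyphenyl]ethan-1-one
Conditions: BnBr (1.0 equiv), K2CO3 (1.0 equiv), DMF, 0 °C to rt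
Reagents that add atoms: benzyl bromide, BrCc1ccccc1
Why: Williamson etherification with one equivalent of base and halide, in which the para OH, the most acidic and the only one not hydrogen-bonded to the ketone, should react first, any over-benzylated material being compound 2 and usable in step 2.

Step 9
Reactants: 11 4-(Kf-oxy)benzyl bromide; 12 1-[4-(benzyloxy)-2,6-dihydroxyphenyl]ethan-1-one
Product: 13 1-[4-(benzyloxy)-2-hydroxy-6-{[4-(Kf-oxy)benzyl]oxy}phenyl]ethan-1-one
Conditions: 12 (1.5 equiv), K2CO3, DMF, rt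
Reagents that add atoms: none
Why: Williamson etherification in which one of the two equivalent ortho phenoxides displaces the benzylic bromide, the excess of 12 and the hydrogen bond of the remaining OH holding the reaction at mono-alkylation.

Step 10
Reactants: 13 1-[4-(benzyloxy)-2-hydroxy-6-{[4-(Kf-oxy)benzyl]oxy}phenyl]ethan-1-one
Product: 14 1-[4-(benzyloxy)-2-{[4-(Kf-oxy)benzyl]oxy}-6-(triisopropylsilyloxy)phenyl]ethan-1-one
Conditions: TIPSCl, imidazole, DMAP (cat.), DMF, rt to 40 °C
Reagents that add atoms: chlorotriisopropylsilane, CC(C)[Si](Cl)(C(C)C)C(C)C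
Why: Imidazole-promoted silylation of the remaining phenol installs a bulky silyl ether that has no C–H bond within reach of the later carbene and is removable by fluoride without Lewis acid.

Step 11
Reactants: 14 1-[4-(benzyloxy)-2-{[4-(Kf-oxy)benzyl]oxy}-6-(triisopropylsilyloxy)phenyl]ethan-1-one
Product: 16 2-diazo-1-[4-(benzyloxy)-2-{[4-(Kf-oxy)benzyl]oxy}-6-(triisopropylsilyloxy)phenyl]ethan-1-one, via trifluoroacetyl ketone 15 (not isolated)
Conditions: LiN(SiMe3)2 (1.1 equiv), THF, −78 °C; CF3CO2CH2CF3, −78 °C; dilute HCl quench; then 4-acetamidobenzenesulfonyl azide, Et3N, H2O (1 equiv), MeCN/CH2Cl2, rt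
Reagents that add atoms: 4-acetamidobenzenesulfonyl azide, CC(=O)Nc1ccc(cc1)S(=O)(=O)N=[N+]=[N-]; 2,2,2-trifluoroethyl trifluoroacetate, O=C(OCC(F)(F)F)C(F)(F)F (its trifluoroacetyl group is present in 15 only)
Why: Regitz diazo transfer in its detrifluoroacetylative variant, in which the kinetic lithium enolate of the only enolisable ketone is trifluoroacetylated and the activated diketone takes the diazo group from the sulfonyl azide with loss of the trifluoroacetyl group.

Step 12
Reactants: 16 2-diazo-1-[4-(benzyloxy)-2-{[4-(Kf-oxy)benzyl]oxy}-6-(triisopropylsilyloxy)phenyl]ethan-1-one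
Product: 17 (2S)-7-(benzyloxy)-2-[4-(Kf-oxy)phenyl]-5-(triisopropylsilyloxy)chroman-4-one
Conditions: Rh2(DOSP)4 (2 mol%, whichever enantiomer gives the (2S) product), CH2Cl2, 0 °C to rt, slow addition of 16 at high dilution
Reagents that add atoms: none
Why: Rh2(DOSP)4, the dirhodium tetrakis[N-(4-dodecylphenylsulfonyl)prolinate] of divalent rhodium, expels N2 from the diazoketone and gives an electrophilic rhodium carbene at the future C3, which inserts into a C–H bond of the neighbouring OCH2 group through a concerted, asynchronous three-centre transition state with build-up of positive charge on carbon, so that C2–C3 forms with retention at C2. The closest known reaction type is the enantioselective intramolecular C–H insertion of 2-alkoxyaryl alpha-diazoketones to chroman-4-ones under chiral dirhodium prolinate catalysis. Ring C closes as a six-membered ring by 1,6-insertion, because the position that would give a five-membered ring is occupied by the ether oxygen and the first C–H bond in reach is the one alpha to it. C2 is the only new stereocenter and is set by the catalyst, whose chiral prolinate ligands differentiate the two enantiotopic benzylic hydrogens, replacement of the pro-S hydrogen by C3 giving (2S). The step needs C–H insertion to win over oxonium ylide formation with [1,2]-benzyl shift and over carbene dimerisation, which is served by the hydridic character of a C–H bond that is benzylic, alpha to oxygen and para to an aryloxy donor, by the low basicity of an ether oxygen conjugated to the ketone, and by slow addition at high dilution. Site selectivity is secured by the substrate itself, since the second ortho substituent is a silyl ether with no C–H bond within range and the ring A para benzyl ether and the three flavonol benzyl ethers cannot reach the carbene.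

Step 13
Reactants: 17 (2S)-7-(benzyloxy)-2-[4-(Kf-oxy)phenyl]-5-(triisopropylsilyloxy)chroman-4-one
Product: 18 (2S)-7-(benzyloxy)-5-hydroxy-2-[4-(Kf-oxy)phenyl]chroman-4-one
Conditions: Bu4NF (1.1 equiv), AcOH (1.2 equiv), THF, 0 °C
Reagents that add atoms: none
Why: Fluoride-induced desilylation of the aryl silyl ether, buffered with acetic acid so that no free phenoxide or enolate is present to open ring C by retro-oxa-Michael reaction and erode C2.

Step 14
Reactants: 18 (2S)-7-(benzyloxy)-5-hydroxy-2-[4-(Kf-oxy)phenyl]chroman-4-one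
Product: 19 (2S)-5,7-dihydroxy-2-(4-{[5,7-dihydroxy-2-(4-hydroxyphenyl)-4-oxo-4H-chromen-3-yl]oxy}phenyl)chroman-4-one
Conditions: H2 (1 atm), Pd/C (10 wt% Pd on carbon), EtOAc/MeOH, rt
Reagents that add atoms: none
Why: Catalytic hydrogenolysis of the four aryl benzyl ethers under neutral conditions, which should leave the flavonol double bond, both carbonyls and the C2 stereocenter untouched when the reaction is stopped at full debenzylation.

Compound list

1 | 2',4',6'-trihydroxyacetophenone | CC(=O)c1c(O)cc(O)cc1O | starting material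
2 | 1-[2,4-bis(benzyloxy)-6-hydroxyphenyl]ethan-1-one | CC(=O)c1c(O)cc(OCc2ccccc2)cc1OCc1ccccc1 | intermediate
3 | 4-(benzyloxy)benzaldehyde | O=Cc1ccc(OCc2ccccc2)cc1 | starting material
4 | (E)-1-[2,4-bis(benzyloxy)-6-hydroxyphenyl]-3-[4-(benzyloxy)phenyl]prop-2-en-1-one | O=C(/C=C/c1ccc(OCc2ccccc2)cc1)c1c(O)cc(OCc2ccccc2)cc1OCc1ccccc1 | intermediate
5 | 5,7-bis(benzyloxy)-2-[4-(benzyloxy)phenyl]-4H-chromen-4-one | O=c1cc(-c2ccc(OCc3ccccc3)cc2)oc2cc(OCc3ccccc3)cc(OCc3ccccc3)c12 | intermediate
6 | 5,7-bis(benzyloxy)-2-[4-(benzyloxy)phenyl]-2,3-epoxychroman-4-one (racemic, cis-fused epoxide; not isolated) | O=C1C2OC2(c3ccc(OCc4ccccc4)cc3)Oc3cc(OCc4ccccc4)cc(OCc4ccccc4)c31 | intermediate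
7 | 5,7-bis(benzyloxy)-2-[4-(benzyloxy)phenyl]-3-hydroxy-4H-chromen-4-one (5,7,4'-tri-O-benzylkaempferol) | O=c1c(O)c(-c2ccc(OCc3ccccc3)cc2)oc2cc(OCc3ccccc3)cc(OCc3ccccc3)c12 | intermediate
8 | 4-fluorobenzaldehyde | O=Cc1ccc(F)cc1 | starting material
9 | 4-({5,7-bis(benzyloxy)-2-[4-(benzyloxy)phenyl]-4-oxo-4H-chromen-3-yl}oxy)benzaldehyde | O=Cc1ccc(Oc2c(-c3ccc(OCc4ccccc4)cc3)oc3cc(OCc4ccccc4)cc(OCc4ccccc4)c3c2=O)cc1 | intermediate
10 | 5,7-bis(benzyloxy)-2-[4-(benzyloxy)phenyl]-3-[4-(hydroxymethyl)phenoxy]-4H-chromen-4-one | OCc1ccc(Oc2c(-c3ccc(OCc4ccccc4)cc3)oc3cc(OCc4ccccc4)cc(OCc4ccccc4)c3c2=O)cc1 | intermediate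
11 | 5,7-bis(benzyloxy)-2-[4-(benzyloxy)phenyl]-3-[4-(bromomethyl)phenoxy]-4H-chromen-4-one | BrCc1ccc(Oc2c(-c3ccc(OCc4ccccc4)cc3)oc3cc(OCc4ccccc4)cc(OCc4ccccc4)c3c2=O)cc1 | intermediate
12 | 1-[4-(benzyloxy)-2,6-dihydroxyphenyl]ethan-1-one | CC(=O)c1c(O)cc(OCc2ccccc2)cc1O | intermediate
13 | 3-{4-[(2-acetyl-5-(benzyloxy)-3-hydroxyphenoxy)methyl]phenoxy}-5,7-bis(benzyloxy)-2-[4-(benzyloxy)phenyl]-4H-chromen-4-one | CC(=O)c1c(O)cc(OCc2ccccc2)cc1OCc1ccc(Oc2c(-c3ccc(OCc4ccccc4)cc3)oc3cc(OCc4ccccc4)cc(OCc4ccccc4)c3c2=O)cc1 | intermediate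
14 | 3-{4-[(2-acetyl-5-(benzyloxy)-3-{[tri(propan-2-yl)silyl]oxy}phenoxy)methyl]phenoxy}-5,7-bis(benzyloxy)-2-[4-(benzyloxy)phenyl]-4H-chromen-4-one | CC(=O)c1c(O[Si](C(C)C)(C(C)C)C(C)C)cc(OCc2ccccc2)cc1OCc1ccc(Oc2c(-c3ccc(OCc4ccccc4)cc3)oc3cc(OCc4ccccc4)cc(OCc4ccccc4)c3c2=O)cc1 | intermediate
15 | 4,4,4-trifluoro-1-aryl-butane-1,3-dione derived from 14 (aryl as in 14; crude, not isolated) | O=C(CC(=O)C(F)(F)F)c1c(O[Si](C(C)C)(C(C)C)C(C)C)cc(OCc2ccccc2)cc1OCc1ccc(Oc2c(-c3ccc(OCc4ccccc4)cc3)oc3cc(OCc4ccccc4)cc(OCc4ccccc4)c3c2=O)cc1 | intermediate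
16 | 3-{4-[(5-(benzyloxy)-2-(diazoacetyl)-3-{[tri(propan-2-yl)silyl]oxy}phenoxy)methyl]phenoxy}-5,7-bis(benzyloxy)-2-[4-(benzyloxy)phenyl]-4H-chromen-4-one | [N-]=[N+]=CC(=O)c1c(O[Si](C(C)C)(C(C)C)C(C)C)cc(OCc2ccccc2)cc1OCc1ccc(Oc2c(-c3ccc(OCc4ccccc4)cc3)oc3cc(OCc4ccccc4)cc(OCc4ccccc4)c3c2=O)cc1 | intermediate
17 | (2S)-7-(benzyloxy)-2-[4-({5,7-bis(benzyloxy)-2-[4-(benzyloxy)phenyl]-4-oxo-4H-chromen-3-yl}oxy)phenyl]-5-{[tri(propan-2-yl)silyl]oxy}-2,3-dihydro-4H-chromen-4-one | O=C1C[C@@H](c2ccc(Oc3c(-c4ccc(OCc5ccccc5)cc4)oc4cc(OCc5ccccc5)cc(OCc5ccccc5)c4c3=O)cc2)Oc2cc(OCc3ccccc3)cc(O[Si](C(C)C)(C(C)C)C(C)C)c21 | intermediate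
18 | (2S)-7-(benzyloxy)-2-[4-({5,7-bis(benzyloxy)-2-[4-(benzyloxy)phenyl]-4-oxo-4H-chromen-3-yl}oxy)phenyl]-5-hydroxy-2,3-dihydro-4H-chromen-4-one | O=C1C[C@@H](c2ccc(Oc3c(-c4ccc(OCc5ccccc5)cc4)oc4cc(OCc5ccccc5)cc(OCc5ccccc5)c4c3=O)cc2)Oc2cc(OCc3ccccc3)cc(O)c21 | intermediate
19 | (2S)-5,7-dihydroxy-2-(4-{[5,7-dihydroxy-2-(4-hydroxyphenyl)-4-oxo-4H-chromen-3-yl]oxy}phenyl)-2,3-dihydro-4H-chromen-4-one (CNP0144321.1) | O=C1C[C@@H](c2ccc(Oc3c(-c4ccc(O)cc4)oc4cc(O)cc(O)c4c3=O)cc2)Oc2cc(O)cc(O)c21 | target

Total step count: 14.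
Longest linear sequence: 13 steps (steps 1 to 7, then 9 to 14); step 8 is a one-step side branch.

Steps most likely to fail

1. Step 12. The carbene may be drained into an oxonium ylide at the ether oxygen that undergoes a [1,2]-benzyl shift to a benzofuranone, or the catalyst may discriminate poorly between the two enantiotopic hydrogens. The fallback replaces the carbene chemistry by chalcone ring closure and resolution; it sets out from aldehyde 9 and ketone 2 and leaves out steps 6 to 13. Claisen–Schmidt condensation (KOH, EtOH/THF, rt) should give the chalcone (E)-1-[2,4-bis(benzyloxy)-6-hydroxyphenyl]-3-[4-(Kf-oxy)phenyl]prop-2-en-1-one F1. Oxa-Michael cyclisation (NaOAc, EtOH, reflux) should give the racemic flavanone 5,7-bis(benzyloxy)-2-[4-(Kf-oxy)phenyl]chroman-4-one F2. Preparative chromatography on a chiral stationary phase (amylose tris(3,5-dimethylphenylcarbamate), supercritical CO2/MeOH) should separate the (2S)-enantiomer (2S)-5,7-bis(benzyloxy)-2-[4-(Kf-oxy)phenyl]chroman-4-one F3; the (2R)-antipode can be returned to the cyclisation conditions for equilibration. Hydrogenolysis of the five benzyl ethers of F3 (H2, Pd/C, EtOAc/MeOH, rt) comes back to the route at the target 19.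

2. Step 5. The hindered, weakly nucleophilic flavonolate may substitute too slowly and decompose at the temperature the substitution needs. The fallback is a metal-free arylation with a hypervalent iodine reagent near room temperature; it sets out from flavonol 7. 4-Iodobenzaldehyde is oxidised and coupled in one pot (mCPBA, TsOH·H2O, MeCN; then 1,3,5-trimethoxybenzene) to (4-formylphenyl)(2,4,6-trimethoxyphenyl)iodonium tosylate F4. Treatment of 7 with F4 and K2CO3 in MeCN/toluene at rt to 40 °C should transfer the formylphenyl group to the 3-oxygen by ligand coupling, the trimethoxyphenyl group staying on iodine. The sequence comes back to the route at aldehyde 9.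

3. Step 11. The silyl group may migrate to the enolate oxygen or be lost under the strongly basic conditions, or the enolate may add to the flavone. The fallback is a base-free diazo transfer through an enaminone; it sets out from ketone 14. Condensation with N,N-dimethylformamide dimethyl acetal (toluene, 100 °C) should give the enaminone 3-{4-[(5-(benzyloxy)-2-[(2E)-3-(dimethylamino)prop-2-enoyl]-3-{[tri(propan-2-yl)silyl]oxy}phenoxy)methyl]phenoxy}-5,7-bis(benzyloxy)-2-[4-(benzyloxy)phenyl]-4H-chromen-4-one F5. Tosyl azide (CH2Cl2, rt to 40 °C) should add across the enamine double bond, and fragmentation of the triazoline releases the N-sulfonylformamidine. The sequence comes back to the route at diazoketone 16.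

Further compounds

F1 | step 12 | (E)-1-[2,4-bis(benzyloxy)-6-hydroxyphenyl]-3-[4-({5,7-bis(benzyloxy)-2-[4-(benzyloxy)phenyl]-4-oxo-4H-chromen-3-yl}oxy)phenyl]prop-2-en-1-one | O=C(/C=C/c1ccc(Oc2c(-c3ccc(OCc4ccccc4)cc3)oc3cc(OCc4ccccc4)cc(OCc4ccccc4)c3c2=O)cc1)c1c(O)cc(OCc2ccccc2)cc1OCc1ccccc1
F2 | step 12 | racemic 5,7-bis(benzyloxy)-2-[4-({5,7-bis(benzyloxy)-2-[4-(benzyloxy)phenyl]-4-oxo-4H-chromen-3-yl}oxy)phenyl]-2,3-dihydro-4H-chromen-4-one | O=C1CC(c2ccc(Oc3c(-c4ccc(OCc5ccccc5)cc4)oc4cc(OCc5ccccc5)cc(OCc5ccccc5)c4c3=O)cc2)Oc2cc(OCc3ccccc3)cc(OCc3ccccc3)c21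
F3 | step 12 | (2S)-5,7-bis(benzyloxy)-2-[4-({5,7-bis(benzyloxy)-2-[4-(benzyloxy)phenyl]-4-oxo-4H-chromen-3-yl}oxy)phenyl]-2,3-dihydro-4H-chromen-4-one | O=C1C[C@@H](c2ccc(Oc3c(-c4ccc(OCc5ccccc5)cc4)oc4cc(OCc5ccccc5)cc(OCc5ccccc5)c4c3=O)cc2)Oc2cc(OCc3ccccc3)cc(OCc3ccccc3)c21
F4 | step 5 | (4-formylphenyl)(2,4,6-trimethoxyphenyl)iodonium 4-methylbenzenesulfonate | O=Cc1ccc([I+]c2c(OC)cc(OC)cc2OC)cc1.Cc1ccc(S(=O)(=O)[O-])cc1
F5 | step 11 | 3-{4-[(5-(benzyloxy)-2-[(2E)-3-(dimethylamino)prop-2-enoyl]-3-{[tri(propan-2-yl)silyl]oxy}phenoxy)methyl]phenoxy}-5,7-bis(benzyloxy)-2-[4-(benzyloxy)phenyl]-4H-chromen-4-one | CN(C)/C=C/C(=O)c1c(O[Si](C(C)C)(C(C)C)C(C)C)cc(OCc2ccccc2)cc1OCc1ccc(Oc2c(-c3ccc(OCc4ccccc4)cc3)oc3cc(OCc4ccccc4)cc(OCc4ccccc4)c3c2=O)cc1
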